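**Retrosynthetic overview**
1. Numbering: C2–C8a is the tetrahydrochromone unit (ring A = carbocycle C4a‑C5‑C6‑C7‑C8‑C8a, ring B = its γ‑pyrone). Primed atoms are the aromatic chromone unit (ring C = γ‑pyrone, ring D = benzene). The last disconnection removes acid‑labile groups from O8 and O7'.
2. Ring A is opened at C6–C7. A pyrone carrying C5H(OAr)–CH=CH2 on C4a and C8H(OSi)–CH=CH2 on C8a is closed by ring‑closing metathesis, and the same ruthenium then syn‑dihydroxylates the new alkene in the same flask, which sets C6 and C7.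
3. Enabling feature: the C4a=C8a double bond of ring B holds C5 and C8 cis and coplanar, so the substrate is a Z‑locked 1,7‑diene. O5 and O8 lie on the same face of ring A, so only the opposite face of C6=C7 is open.
4. The C5–O6' bond comes from an iridium‑catalysed branched‑selective asymmetric allylic etherification, which joins the two halves and sets C5. The C4a–C5 bond comes from a Stille coupling of an enol triflate. C8 comes from a catalytic asymmetric vinylation of a pyrone aldehyde. Ring B is bought as chlorokojic acid.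
5. Ring C is made by Claisen condensation and cyclodehydration on a bought ring D, followed by demethylation and selective 7'‑O protection. Order of ring formation: B and D bought, C first, A last.

Key step: step 16

Remark: the minor Z isomer from the Wittig step is carried along, because the next step removes that double bond.

**Step 1**
Reactants: 1 1-(2-hydroxy-4,5-dimethoxyphenyl)ethan-1-one; 2 methyl 3-phenylpropanoate
Product: 4 6,7-dimethoxy-2-(2-phenylethyl)-4H-chromen-4-one, via diketone 3 (not isolated)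
Conditions: NaH (4 equiv), THF, reflux; then conc. HCl, MeOH, reflux
Reagents that add atoms: none
Why: A crossed Claisen condensation of the acetophenone dianion with the ester should give the 1,3‑diketone, whose phenol closes ring C by acid‑catalysed cyclodehydration (the standard chromone synthesis); no stereocenter is formed.

**Step 2**
Reactants: 4 6,7-dimethoxy-2-(2-phenylethyl)-4H-chromen-4-one
Product: 5 6,7-dihydroxy-2-(2-phenylethyl)-4H-chromen-4-one
Conditions: BBr3 (4 equiv), CH2Cl2, −78 °C → rt; then H2O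
Reagents that add atoms: none
Why: Lewis‑acid cleavage of aryl methyl ethers with BBr3 should remove both methyl groups, and the chromone core tolerates the reagent.

**Step 3**
Reactants: 5 6,7-dihydroxy-2-(2-phenylethyl)-4H-chromen-4-one
Product: 6 6-hydroxy-7-(methoxymethoxy)-2-(2-phenylethyl)-4H-chromen-4-one
Conditions: MOMCl (1.05 equiv), K2CO3 (1.1 equiv), acetone, 0 °C → rt
Reagents that add atoms: chloromethyl methyl ether, COCCl
Why: In this Williamson‑type O‑alkylation the 7'‑OH is para to C4'=O (a vinylogous acid) and is the more acidic, so one equivalent of weak base should ionise and alkylate it alone and leave the 6'‑OH free.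

**Step 4**
Reactants: 7 2-(chloromethyl)-5-hydroxy-4H-pyran-4-one (chlorokojic acid)
Product: 8 [(5-hydroxy-4-oxo-4H-pyran-2-yl)methyl]triphenylphosphonium chloride
Conditions: PPh3, MeCN, reflux
Reagents that add atoms: triphenylphosphine, c1ccc(cc1)P(c1ccccc1)c1ccccc1
Why: SN2 quaternisation of the phosphine by the activated, allylic‑type primary chloride should give the salt by precipitation.

**Step 5**
Reactants: 8 [(5-hydroxy-4-oxo-4H-pyran-2-yl)methyl]triphenylphosphonium chloride; 9 benzaldehyde
Product: 10 5-hydroxy-2-[(E)-2-phenylethenyl]-4H-pyran-4-one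
Conditions: NaOMe (2.2 equiv), MeOH, 0 °C → rt
Reagents that add atoms: none
Why: This is a Wittig olefination of a ylide stabilised through the pyrone carbonyl; the second equivalent of base covers the enolic OH, and the alkene geometry is of no consequence.

**Step 6**
Reactants: 10 5-hydroxy-2-[(E)-2-phenylethenyl]-4H-pyran-4-one
Product: 11 5-hydroxy-2-(2-phenylethyl)-4H-pyran-4-one
Conditions: H2 (1 atm), Pd/C, EtOAc/MeOH, rt
Reagents that add atoms: none
Why: Catalytic hydrogenation should saturate the styrene‑type double bond much faster than the vinylogous‑ester double bonds of the pyrone ring.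

**Step 7**
Reactants: 11 5-hydroxy-2-(2-phenylethyl)-4H-pyran-4-one; 12 formaldehyde
Product: 13 3-hydroxy-2-(hydroxymethyl)-6-(2-phenylethyl)-4H-pyran-4-one
Conditions: 37% aq. HCHO, NaOH (1.1 equiv), H2O/MeOH, rt; then HCl to pH 2
Reagents that add atoms: none
Why: An aldol‑type (Lederer–Manasse) hydroxymethylation of the enolate should occur at the only free carbon ortho to the enolic OH (the future C8a), as is established for kojic acid and allomaltol, and it brings in C8.

**Step 8**
Reactants: 13 3-hydroxy-2-(hydroxymethyl)-6-(2-phenylethyl)-4H-pyran-4-one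
Product: 14 2-(hydroxymethyl)-4-oxo-6-(2-phenylethyl)-4H-pyran-3-yl trifluoromethanesulfonate
Conditions: PhNTf2 (1.05 equiv), Et3N, CH2Cl2, 0 °C → rt
Reagents that add atoms: N-phenylbis(trifluoromethanesulfonimide), O=S(=O)(C(F)(F)F)N(c1ccccc1)S(=O)(=O)C(F)(F)F
Why: This is a chemoselective O‑sulfonylation, because only the acidic enol is ionised by the amine and the mild triflyl donor should leave the primary alcohol untouched.

**Step 9**
Reactants: 14 2-(hydroxymethyl)-4-oxo-6-(2-phenylethyl)-4H-pyran-3-yl trifluoromethanesulfonate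
Product: 15 2-formyl-4-oxo-6-(2-phenylethyl)-4H-pyran-3-yl trifluoromethanesulfonate
Conditions: Dess–Martin periodinane, CH2Cl2, 0 °C → rt
Reagents that add atoms: none
Why: Dess–Martin oxidation should take the primary alcohol to the aldehyde under neutral conditions that spare the enol triflate.

**Step 10**
Reactants: 15 2-formyl-4-oxo-6-(2-phenylethyl)-4H-pyran-3-yl trifluoromethanesulfonate; 16 vinylmagnesium bromide
Product: 17 2-[(1S)-1-hydroxyprop-2-en-1-yl]-4-oxo-6-(2-phenylethyl)-4H-pyran-3-yl trifluoromethanesulfonate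
Conditions: 16 (2.4 equiv), ZnCl2 (1.2 equiv), THF/toluene, 0 °C; tetraethylethylenediamine, (−)-MIB [(2S)-3-exo-morpholinoisoborneol, 10 mol %], then 15, −20 °C
Reagents that add atoms: none
Why: This is an amino‑alcohol‑catalysed asymmetric addition of an alkenylzinc reagent to an aldehyde, in which the zinc chelate of (−)-MIB (the antipode that gives S carbinols from aryl aldehydes) should deliver vinyl to the Si face and set C8 as S.

**Step 11**
Reactants: 17 2-[(1S)-1-hydroxyprop-2-en-1-yl]-4-oxo-6-(2-phenylethyl)-4H-pyran-3-yl trifluoromethanesulfonate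
Product: 18 2-[(1S)-1-(tert-butyldimethylsilyloxy)prop-2-en-1-yl]-4-oxo-6-(2-phenylethyl)-4H-pyran-3-yl trifluoromethanesulfonate
Conditions: TBSOTf, 2,6-lutidine, CH2Cl2, −78 → 0 °C
Reagents that add atoms: tert-butyldimethylsilyl trifluoromethanesulfonate, CC(C)(C)[Si](C)(C)OS(=O)(=O)C(F)(F)F
Why: O‑silylation with the reactive silyl triflate should protect the hindered secondary alcohol without touching C8 and install the bulky group that later shields one face of ring A.

**Step 12**
Reactants: 19 prop-2-yn-1-ol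
Product: 20 (E)-3-(tributylstannyl)prop-2-en-1-ol
Conditions: Bu3SnH (1.1 equiv), AIBN (cat.), neat, 80 °C
Reagents that add atoms: tributyltin hydride, CCCC[SnH](CCCC)CCCC
Why: In this radical hydrostannation of a terminal alkyne, reversible stannyl‑radical addition should equilibrate the adducts toward the E terminal stannane, which is then purified by chromatography.

**Step 13**
Reactants: 18 2-[(1S)-1-(tert-butyldimethylsilyloxy)prop-2-en-1-yl]-4-oxo-6-(2-phenylethyl)-4H-pyran-3-yl trifluoromethanesulfonate; 20 (E)-3-(tributylstannyl)prop-2-en-1-ol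
Product: 21 2-[(1S)-1-(tert-butyldimethylsilyloxy)prop-2-en-1-yl]-3-[(E)-3-hydroxyprop-1-en-1-yl]-6-(2-phenylethyl)-4H-pyran-4-one
Conditions: Pd(PPh3)4 (5 mol %), LiCl (3 equiv), THF, 65 °C
Reagents that add atoms: none
Why: In this Stille coupling zerovalent palladium inserts into the C4a–OTf bond and the alkenyl group is transferred with retention of the E geometry, which forms C4a–C5 at a position fixed by the former enol oxygen; the allylic silyl ether is not ionised.

**Step 14**
Reactants: 21 2-[(1S)-1-(tert-butyldimethylsilyloxy)prop-2-en-1-yl]-3-[(E)-3-hydroxyprop-1-en-1-yl]-6-(2-phenylethyl)-4H-pyran-4-one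
Product: 22 (E)-3-{2-[(1S)-1-(tert-butyldimethylsilyloxy)prop-2-en-1-yl]-4-oxo-6-(2-phenylethyl)-4H-pyran-3-yl}prop-2-en-1-yl methyl carbonate
Conditions: ClCO2Me, pyridine, CH2Cl2, 0 °C
Reagents that add atoms: methyl chloroformate, COC(=O)Cl
Why: Simple O‑acylation should turn the primary allylic alcohol into the leaving group needed for allyl‑metal chemistry.

**Step 15**
Reactants: 22 (E)-3-{2-[(1S)-1-(tert-butyldimethylsilyloxy)prop-2-en-1-yl]-4-oxo-6-(2-phenylethyl)-4H-pyran-3-yl}prop-2-en-1-yl methyl carbonate; 6 6-hydroxy-7-(methoxymethoxy)-2-(2-phenylethyl)-4H-chromen-4-one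
Product: 24 2-[(1S)-1-(tert-butyldimethylsilyloxy)prop-2-en-1-yl]-3-[(1R)-1-{[7-(methoxymethoxy)-4-oxo-2-(2-phenylethyl)-4H-chromen-6-yl]oxy}prop-2-en-1-yl]-6-(2-phenylethyl)-4H-pyran-4-one, via lithium phenoxide 23 (not isolated)
Conditions: 6 (1.5 equiv), n-BuLi (1.1 equiv), THF, 0 °C; then 22, [Ir(cod)Cl]2 (2 mol %), O,O'-(1,1'-binaphthyl-2,2'-diyl) N,N-bis(1-phenylethyl)phosphoramidite (4 mol %, pre-activated with n-PrNH2; the antipode that gives R 1-arylallyl aryl ethers), THF, 25–50 °C
Reagents that add atoms: n-butyllithium, [Li]CCCC (lithium of 23 only)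
Why: In this iridium‑catalysed asymmetric allylic etherification the cyclometalated iridium–phosphoramidite ionises the linear carbonate to an allyl complex that aryloxides attack at the substituted terminus, so the ligand antipode should fix the face and set C5 (R in 24, the S centre of the target after the change of priorities) independently of remote C8, while the excess of free 6 buffers the methoxide that is released.

**Step 16**
Reactants: 24 2-[(1S)-1-(tert-butyldimethylsilyloxy)prop-2-en-1-yl]-3-[(1R)-1-{[7-(methoxymethoxy)-4-oxo-2-(2-phenylethyl)-4H-chromen-6-yl]oxy}prop-2-en-1-yl]-6-(2-phenylethyl)-4H-pyran-4-one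
Product: 26 (5S,6S,7R,8S)-8-(tert-butyldimethylsilyloxy)-6,7-dihydroxy-5-{[7-(methoxymethoxy)-4-oxo-2-(2-phenylethyl)-4H-chromen-6-yl]oxy}-2-(2-phenylethyl)-5,6,7,8-tetrahydro-4H-chromen-4-one, via dihydrochromone 25 (not isolated)
Conditions: second-generation Grubbs catalyst (5 mol %), EtOAc, 60 °C; then 0 °C, MeCN, H2O, NaIO4 (1.5 equiv), CeCl3·7H2O (10 mol %), 15 min
Reagents that add atoms: sodium periodate, [Na+].[O-]I(=O)(=O)=O; water, O
Why: The ruthenium alkylidene takes up one vinyl group, and ring‑closing olefin metathesis (metallacyclobutane formation and cycloreversion, with loss of ethene) joins C6 to C7 and closes ring A as a six‑membered ring from a 1,7‑diene whose two arms are held cis and in plane by the C4a=C8a bond of ring B, giving 25. NaIO4 then oxidises the ruthenium left in the flask to RuO4, which adds to C6=C7 in a concerted suprafacial [3+2] step, and CeCl3‑assisted hydrolysis of the ruthenate ester releases the cis‑diol; the closest known reaction type is the one‑flask ring‑closing metathesis/ruthenium‑catalysed syn‑dihydroxylation of dienes to cyclic cis‑diols. C6 and C7 are controlled by C5 and C8: allylic 1,3‑strain against C4=O and against the substituents of ring B pushes the aryloxy and silyloxy groups into pseudoaxial positions on the same face of the nearly flat cyclohexa‑1,4‑diene‑type ring, so the oxidant should reach only the opposite face and give the 5,6‑trans, 6,7‑cis, 7,8‑trans array of the target. The step needs chemoselectivity for C6=C7 over C2=C3, C2'=C3' and the arenes, which is secured because the pyrone double bonds are trisubstituted vinylogous esters whereas C6=C7 is an isolated cis‑disubstituted alkene, and because contact with RuO4 is limited to minutes at 0 °C. Running both events in one flask spares the isolation of 25, which could lose the phenol and the silanol and become a fully aromatic chromone.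

**Step 17**
Reactants: 26 (5S,6S,7R,8S)-8-(tert-butyldimethylsilyloxy)-6,7-dihydroxy-5-{[7-(methoxymethoxy)-4-oxo-2-(2-phenylethyl)-4H-chromen-6-yl]oxy}-2-(2-phenylethyl)-5,6,7,8-tetrahydro-4H-chromen-4-one
Product: 27 (5S,6S,7R,8S)-6,7,8-trihydroxy-5-{[7-hydroxy-4-oxo-2-(2-phenylethyl)-4H-chromen-6-yl]oxy}-2-(2-phenylethyl)-5,6,7,8-tetrahydro-4H-chromen-4-one (target)
Conditions: HCl (1.25 M in MeOH), 0 °C → rt
Reagents that add atoms: none
Why: Acid‑catalysed acetal exchange and desilylation should remove both protecting groups in one operation, while protonation of the pyrone carbonyl and the inductive effect of O6 disfavour ionisation at C5 and C8, so the ether and all four stereocenters should persist.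

**Compound list**
1 | 1-(2-hydroxy-4,5-dimethoxyphenyl)ethan-1-one | CC(=O)c1cc(OC)c(OC)cc1O | starting material
2 | methyl 3-phenylpropanoate | COC(=O)CCc1ccccc1 | starting material
3 | 1-(2-hydroxy-4,5-dimethoxyphenyl)-5-phenylpentane-1,3-dione | O=C(CCc1ccccc1)CC(=O)c1cc(OC)c(OC)cc1O | intermediate
4 | 6,7-dimethoxy-2-(2-phenylethyl)-4H-chromen-4-one | O=c1cc(CCc2ccccc2)oc2cc(OC)c(OC)cc12 | intermediate
5 | 6,7-dihydroxy-2-(2-phenylethyl)-4H-chromen-4-one | O=c1cc(CCc2ccccc2)oc2cc(O)c(O)cc12 | intermediate
6 | 6-hydroxy-7-(methoxymethoxy)-2-(2-phenylethyl)-4H-chromen-4-one | O=c1cc(CCc2ccccc2)oc2cc(OCOC)c(O)cc12 | intermediate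
7 | 2-(chloromethyl)-5-hydroxy-4H-pyran-4-one | O=c1cc(CCl)occ1O | starting material
8 | [(5-hydroxy-4-oxo-4H-pyran-2-yl)methyl]triphenylphosphonium chloride | O=c1cc(C[P+](c2ccccc2)(c2ccccc2)c2ccccc2)occ1O.[Cl-] | intermediate
9 | benzaldehyde | O=Cc1ccccc1 | starting material
10 | 5-hydroxy-2-[(E)-2-phenylethenyl]-4H-pyran-4-one | O=c1cc(/C=C/c2ccccc2)occ1O | intermediate
11 | 5-hydroxy-2-(2-phenylethyl)-4H-pyran-4-one | O=c1cc(CCc2ccccc2)occ1O | intermediate
12 | formaldehyde | C=O | starting material
13 | 3-hydroxy-2-(hydroxymethyl)-6-(2-phenylethyl)-4H-pyran-4-one | O=c1cc(CCc2ccccc2)oc(CO)c1O | intermediate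
14 | 2-(hydroxymethyl)-4-oxo-6-(2-phenylethyl)-4H-pyran-3-yl trifluoromethanesulfonate | O=c1cc(CCc2ccccc2)oc(CO)c1OS(=O)(=O)C(F)(F)F | intermediate
15 | 2-formyl-4-oxo-6-(2-phenylethyl)-4H-pyran-3-yl trifluoromethanesulfonate | O=Cc1oc(CCc2ccccc2)cc(=O)c1OS(=O)(=O)C(F)(F)F | intermediate
16 | vinylmagnesium bromide | C=C[Mg]Br | starting material
17 | 2-[(1S)-1-hydroxyprop-2-en-1-yl]-4-oxo-6-(2-phenylethyl)-4H-pyran-3-yl trifluoromethanesulfonate | O=c1cc(CCc2ccccc2)oc([C@@H](O)C=C)c1OS(=O)(=O)C(F)(F)F | intermediate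
18 | 2-[(1S)-1-(tert-butyldimethylsilyloxy)prop-2-en-1-yl]-4-oxo-6-(2-phenylethyl)-4H-pyran-3-yl trifluoromethanesulfonate | O=c1cc(CCc2ccccc2)oc([C@@H](O[Si](C)(C)C(C)(C)C)C=C)c1OS(=O)(=O)C(F)(F)F | intermediate
19 | prop-2-yn-1-ol | C#CCO | starting material
20 | (E)-3-(tributylstannyl)prop-2-en-1-ol | OC/C=C/[Sn](CCCC)(CCCC)CCCC | intermediate
21 | 2-[(1S)-1-(tert-butyldimethylsilyloxy)prop-2-en-1-yl]-3-[(E)-3-hydroxyprop-1-en-1-yl]-6-(2-phenylethyl)-4H-pyran-4-one | O=c1cc(CCc2ccccc2)oc([C@@H](O[Si](C)(C)C(C)(C)C)C=C)c1/C=C/CO | intermediate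
22 | (E)-3-{2-[(1S)-1-(tert-butyldimethylsilyloxy)prop-2-en-1-yl]-4-oxo-6-(2-phenylethyl)-4H-pyran-3-yl}prop-2-en-1-yl methyl carbonate | O=c1cc(CCc2ccccc2)oc([C@@H](O[Si](C)(C)C(C)(C)C)C=C)c1/C=C/COC(=O)OC | intermediate
23 | lithium 7-(methoxymethoxy)-4-oxo-2-(2-phenylethyl)-4H-chromen-6-olate | [Li+].[O-]c1cc2c(=O)cc(CCc3ccccc3)oc2cc1OCOC | intermediate
24 | 2-[(1S)-1-(tert-butyldimethylsilyloxy)prop-2-en-1-yl]-3-[(1R)-1-{[7-(methoxymethoxy)-4-oxo-2-(2-phenylethyl)-4H-chromen-6-yl]oxy}prop-2-en-1-yl]-6-(2-phenylethyl)-4H-pyran-4-one | O=c1cc(CCc2ccccc2)oc([C@@H](O[Si](C)(C)C(C)(C)C)C=C)c1[C@H](Oc1cc2c(=O)cc(CCc3ccccc3)oc2cc1OCOC)C=C | intermediate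
25 | (5R,8S)-8-(tert-butyldimethylsilyloxy)-5-{[7-(methoxymethoxy)-4-oxo-2-(2-phenylethyl)-4H-chromen-6-yl]oxy}-2-(2-phenylethyl)-5,8-dihydro-4H-chromen-4-one | O=c1cc(CCc2ccccc2)oc2c1[C@H](Oc1cc3c(=O)cc(CCc4ccccc4)oc3cc1OCOC)C=C[C@@H]2O[Si](C)(C)C(C)(C)C | intermediate
26 | (5S,6S,7R,8S)-8-(tert-butyldimethylsilyloxy)-6,7-dihydroxy-5-{[7-(methoxymethoxy)-4-oxo-2-(2-phenylethyl)-4H-chromen-6-yl]oxy}-2-(2-phenylethyl)-5,6,7,8-tetrahydro-4H-chromen-4-one | O=c1cc(CCc2ccccc2)oc2c1[C@H](Oc1cc3c(=O)cc(CCc4ccccc4)oc3cc1OCOC)[C@@H](O)[C@@H](O)[C@@H]2O[Si](C)(C)C(C)(C)C | intermediate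
27 | (5S,6S,7R,8S)-6,7,8-trihydroxy-5-{[7-hydroxy-4-oxo-2-(2-phenylethyl)-4H-chromen-6-yl]oxy}-2-(2-phenylethyl)-5,6,7,8-tetrahydro-4H-chromen-4-one | O=c1cc(CCc2ccccc2)oc2c1[C@H](Oc1cc3c(=O)cc(CCc4ccccc4)oc3cc1O)[C@@H](O)[C@@H](O)[C@@H]2O | target

**Step count**
Total step count: 17. Longest linear sequence: 13 (steps 4–11 and 13–17, from chlorokojic acid).

**Steps most likely to fail**

*Step 15.* The allyl terminus is flanked by C4=O and by the bulky C8a substituent. Attack at the unsubstituted terminus, which gives the linear ether, may therefore compete. Facial discrimination may also erode, and the branched ether may re‑ionise.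
- The fallback sets out from 21 and comes back at 24.
- Sharpless asymmetric epoxidation of 21 (Ti(OiPr)4, D‑(−)‑diisopropyl tartrate, t‑BuOOH, 4 Å molecular sieves, CH2Cl2, −20 °C) should address only the free allylic alcohol and give the (2R,3R)-epoxy alcohol F1.
- Phenol 6 with Ti(OiPr)4 in toluene should open F1 at C5 with inversion. C5 is both the pyrone‑bearing (benzylic‑type) carbon and the carbon remote from the CH2OH group. This follows the known opening of 3‑arylglycidols by ortho‑alkoxyphenols and should give the aryloxy diol F2.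
- Garegg–Samuelsson olefination (PPh3, I2, imidazole, toluene, 80 °C) should then turn the terminal 1,2‑diol into the vinyl group of 24.

*Step 16.* The ruthenium carbene may be held by chelation to C4=O. The dihydrochromone may lose the phenol and aromatise before it is oxidised. RuO4 may also cleave the new diol or attack the oxygenated ring D.
- The fallback sets out from 24 and comes back at 26 without passing through an alkene in ring A.
- Ozonolysis of both vinyl groups (O3, CH2Cl2/MeOH, −78 °C, Sudan Red 7B as end‑point indicator, then Me2S) should give the dialdehyde F3, which is used crude.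
- SmI2 (2.5 equiv) with t‑BuOH in THF at −78 °C should then form the same C6–C7 bond by intramolecular pinacol coupling.
- Chelation of both ketyl oxygens to trivalent samarium gives the cis‑diol, and repulsion from O5 and O8 places it anti to both, as in the cyclisation of sugar‑derived 1,6‑dialdehydes to inositols.

*Step 10.* Uncatalysed background addition to the very electrophilic aldehyde may lower the enantioselectivity.
- The fallback sets out from 15 and comes back at 17.
- Direct addition of 16 (THF, −78 °C) should give the racemic allylic alcohol F4.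
- Kinetic resolution with immobilised Candida antarctica lipase B and vinyl acetate in MTBE at 30 °C should acetylate the R enantiomer (large pyrone group, medium vinyl group) to the (R)-acetate F5.
- Alcohol 17 is left behind and is separated by chromatography.

**Further compounds**
F1 | step 15 | 2-[(1S)-1-(tert-butyldimethylsilyloxy)prop-2-en-1-yl]-3-[(2R,3R)-3-(hydroxymethyl)oxiran-2-yl]-6-(2-phenylethyl)-4H-pyran-4-one | O=c1cc(CCc2ccccc2)oc([C@@H](O[Si](C)(C)C(C)(C)C)C=C)c1[C@H]3O[C@@H]3CO
F2 | step 15 | 2-[(1S)-1-(tert-butyldimethylsilyloxy)prop-2-en-1-yl]-3-[(1S,2R)-2,3-dihydroxy-1-{[7-(methoxymethoxy)-4-oxo-2-(2-phenylethyl)-4H-chromen-6-yl]oxy}propyl]-6-(2-phenylethyl)-4H-pyran-4-one | O=c1cc(CCc2ccccc2)oc([C@@H](O[Si](C)(C)C(C)(C)C)C=C)c1[C@H](Oc1cc2c(=O)cc(CCc3ccccc3)oc2cc1OCOC)[C@H](O)CO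
F3 | step 16 | (2R)-2-(tert-butyldimethylsilyloxy)-2-{3-[(1S)-1-{[7-(methoxymethoxy)-4-oxo-2-(2-phenylethyl)-4H-chromen-6-yl]oxy}-2-oxoethyl]-4-oxo-6-(2-phenylethyl)-4H-pyran-2-yl}acetaldehyde | O=c1cc(CCc2ccccc2)oc([C@@H](O[Si](C)(C)C(C)(C)C)C=O)c1[C@H](Oc1cc2c(=O)cc(CCc3ccccc3)oc2cc1OCOC)C=O
F4 | step 10 | racemic 2-(1-hydroxyprop-2-en-1-yl)-4-oxo-6-(2-phenylethyl)-4H-pyran-3-yl trifluoromethanesulfonate | O=c1cc(CCc2ccccc2)oc(C(O)C=C)c1OS(=O)(=O)C(F)(F)F
F5 | step 10 | (1R)-1-[4-oxo-6-(2-phenylethyl)-3-(trifluoromethanesulfonyloxy)-4H-pyran-2-yl]prop-2-en-1-yl acetate | O=c1cc(CCc2ccccc2)oc([C@H](OC(C)=O)C=C)c1OS(=O)(=O)C(F)(F)F
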